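**Retrosynth­etic overview**
1. Target 22 ⇐ 21 by epoxidation of the C10 vinyl group directed by the 9α-OH (last step); 21 ⇐ 19 by unmasking the methylene lactone from its dimethylamine adduct.
2. 8,12-Lactone 19 ⇐ Weinreb amide 18: the lactone formed in the key step sits on O6 and is moved to O8 (open, esterify O6 with (2S)-2-methylbutanoic anhydride, relactonise on O8 in acid, which also frees the enal).
3. O8/O9 ⇐ cis-dihydroxylation of C8=C9 of cycloadduct 10; C15 ⇐ methylenation of the C4 ketone.
4. Key step 9 → 10: intramolecular Diels–Alder reaction of a Z-β-acyloxy enone tethered through its enol-ester oxygen to a 2-dienylacrylate; the cyclohexene and γ-lactone rings and C5, C6, C7, C10 arise together.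
5. 9 ⇐ acid 5 (from (Z)-3-methylpent-2-en-4-yn-1-ol and a phosphonoacrylate) + ynone 8 (from ethyl diethoxyacetate and ethynylmagnesium bromide). Ring order: cyclohexene + lactone together, relocated lactone, epoxide last.

Assumption: ring carbons are called C5–C10 (elemane numbering: C10 carries C14 and C1–C2, C5 carries C4(=C15)–C3, C7 carries C11(=C13)–C12), β is the face of the C10 methyl group and α the opposite face; compounds 1, 3, 6, 7 and 17 are taken as commercial.

**Route**

Step 1
Reactants: 1 (2Z)-3-methylpent-2-en-4-yn-1-ol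
Product: 2 (2Z)-3-methylpent-2-en-4-ynal
Conditions: MnO2 (10 equiv), CH2Cl2, 0 °C to rt; used at once
Reagents that add atoms: none
Why: Allylic alcohol oxidation on MnO2 stops at the aldehyde, leaves the alkyne alone and, being neutral, keeps the Z-alkene (no new stereocenter).

Step 2
Reactants: 2 (2Z)-3-methylpent-2-en-4-ynal; 3 ethyl 2-[(diethoxyphosphoryl)methyl]prop-2-enoate
Product: 4 ethyl (3E,5Z)-6-methyl-2-methylideneocta-3,5-dien-7-ynoate
Conditions: NaH, THF, 0 °C; kept cold and dilute
Reagents that add atoms: none
Why: Horner–Wadsworth–Emmons olefination through the phosphorus-bearing carbon of the allyl phosphonate anion gives the 2-alkoxycarbonyl-1,3-diene with the new C7=C8 bond E, while the Z-enyne (ethynyl cis to the chain) is carried over unchanged.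

Step 3
Reactants: 4 ethyl (3E,5Z)-6-methyl-2-methylideneocta-3,5-dien-7-ynoate
Product: 5 (3E,5Z)-6-methyl-2-methylideneocta-3,5-dien-7-ynoic acid
Conditions: LiOH, THF/H2O, 0 °C; then 1 M HCl to pH 3
Reagents that add atoms: lithium hydroxide, [Li+].[OH-]
Why: Ester saponification at 0 °C outruns conjugate addition of hydroxide to the hindered triene ester and gives the free acid needed for enol-ester formation (no stereocenter involved).

Step 4
Reactants: 6 ethyl 2,2-diethoxyacetate; 7 ethynylmagnesium bromide
Product: 8 1,1-diethoxybut-3-yn-2-one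
Conditions: THF, −78 °C, inverse addition, cold quench
Reagents that add atoms: none
Why: Acyl substitution of an α,α-dialkoxy ester by an alkynyl Grignard reagent stops at the ketone because the magnesium-chelated tetrahedral adduct survives at −78 °C until the quench (no stereocenter).

Step 5
Reactants: 5 (3E,5Z)-6-methyl-2-methylideneocta-3,5-dien-7-ynoic acid; 8 1,1-diethoxybut-3-yn-2-one
Product: 9 (1Z)-4,4-diethoxy-3-oxobut-1-en-1-yl (3E,5Z)-6-methyl-2-methylideneocta-3,5-dien-7-ynoate
Conditions: Cs2CO3 (5 mol %), MeCN, −20 °C, 1 h; cold chromatography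
Reagents that add atoms: none
Why: Base-catalysed oxa-Michael addition of the carboxylate to the terminal ynone is an anti addition (the allenolate is protonated by free acid on the side remote from the new acyloxy group), so the kinetic product is the Z-β-acyloxy enone with O6 and the C4 ketone cis, the dienophile geometry the cycloaddition needs.

Step 6
Reactants: 9 (1Z)-4,4-diethoxy-3-oxobut-1-en-1-yl (3E,5Z)-6-methyl-2-methylideneocta-3,5-dien-7-ynoate
Product: 10 cycloadduct (cyclohex-8-ene cis-fused at C6/C7 to the α-methylene-γ-lactone; 5β-diethoxyacetyl; 10β-methyl; 10α-ethynyl)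
Conditions: Cu(SbF6)2 (10 mol %), chiral 2,2'-(propane-2,2-diyl)bis(4-tert-butyl-4,5-dihydrooxazole) (11 mol %; enantiomer chosen for the configuration of 10), 4 Å MS, CH2Cl2 (0.01 M), −20 °C to rt
Reagents that add atoms: none
Why: Proposed new method: intramolecular Diels–Alder reaction in which the keto acetal chelates the chiral copper Lewis acid (lower enone LUMO, one dienophile face blocked), bond formation leads from the enone β-carbon C6 to the unhindered diene terminus C7 (five-membered lactone closing), and the endo transition state of the Z-dienophile puts O6, the C4 acyl group and C11 cis (cis-fused lactone, 5β,6β,7β) with the outside methyl β and the slim inside ethynyl α at the new quaternary C10; the closest known chemistry is the bis(oxazoline)–copper-catalysed Diels–Alder reaction of chelating α′-oxygenated enones and the Lewis-acid-promoted cyclisation of ester-tethered trienes.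

Step 7
Reactants: 10 cycloadduct
Product: 12 8α,9α-O-isopropylidene acetal of the cycloadduct, via 8α,9α-diol 11 (not isolated)
Conditions: OsO4 (2 mol %), N-methylmorpholine N-oxide, acetone/H2O, 0 °C to rt; then 2,2-dimethoxypropane, PPTS (cat.), acetone, rt
Reagents that add atoms: N-methylmorpholine N-oxide, C[N+]1([O-])CCOCC1; water, O; 2,2-dimethoxypropane, COC(C)(C)OC
Why: Upjohn syn-dihydroxylation attacks the only electron-rich alkene (C8=C9; the conjugated methylene lactone and the alkyne react far more slowly) from the convex α face opposite the cis-fused lactone and the C10 methyl group, setting 8α-OH and 9α-OH together, and acetal exchange then ties the cis-diol up.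

Step 8
Reactants: 12 8α,9α-O-isopropylidene acetal of the cycloadduct
Product: 13 C4-methylidene compound (5β-(3,3-diethoxyprop-1-en-2-yl))
Conditions: Zn, CH2Br2, TiCl4 (preformed Lombardo reagent), THF/CH2Cl2, 0 °C to rt
Reagents that add atoms: dibromomethane, BrCBr
Why: Takai–Lombardo methylenation is non-basic, so the β-acyloxy ketone becomes the C4=C15 alkene without E1cB loss of the lactone oxygen or epimerisation at C5, and the lactone, acetals and alkyne are left alone (no new stereocenter).

Step 9
Reactants: 13 C4-methylidene compound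
Product: 15 13-(dimethylamino) lactone with 10α-vinyl group (C11 epimers), via 13-(dimethylamino) alkyne lactone 14 (not isolated)
Conditions: Me2NH (2 M in THF), rt; evaporate; then H2 (1 atm), Pd/CaCO3–Pb(OAc)2 (Lindlar catalyst), quinoline, EtOAc, rt
Reagents that add atoms: dimethylamine, CNC
Why: Aza-Michael addition of dimethylamine masks the methylene lactone as its Mannich base (C11 becomes a transient stereocenter, formed as an epimer mixture and erased in step 13), and Lindlar semihydrogenation then reduces the terminal alkyne to the vinyl group while no activated alkene is exposed.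

Step 10
Reactants: 15 13-(dimethylamino) lactone with 10α-vinyl group
Product: 16 6β-hydroxy N-methoxy-N-methyl amide (C12 amide; 8α,9α-acetonide)
Conditions: MeNH(OMe)·HCl, i-PrMgCl, THF, −20 to 0 °C
Reagents that add atoms: N,O-dimethylhydroxylamine hydrochloride, CNOC.Cl
Why: Weinreb aminolysis by the chloromagnesium amide opens the lactone through acyl substitution at C12, which frees the 6β-hydroxyl with its configuration untouched and parks C12 as an amide that does not relactonise under basic conditions.

Step 11
Reactants: 16 6β-hydroxy N-methoxy-N-methyl amide; 17 (2S)-2-methylbutanoic anhydride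
Product: 18 6β-O-[(2S)-2-methylbutanoyl] ester of 16
Conditions: DMAP, Et3N, CH2Cl2, 40 °C
Reagents that add atoms: none
Why: DMAP-catalysed acyl transfer to the only free hydroxyl puts the (2S)-2-methylbutanoate on O6 with retention at C6, and the anhydride is used instead of the acid chloride so that no ketene forms and the acyl α-stereocenter is kept.

Step 12
Reactants: 18 6β-O-[(2S)-2-methylbutanoyl] ester
Product: 19 trans-fused 8α,12-lactone with 13-NMe2, 9α-OH and the C4(=C15)–C3HO enal
Conditions: 2 M HCl, THF, 40 °C; NaHCO3 work-up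
Reagents that add atoms: water, O
Why: Aqueous acid removes the isopropylidene acetal and hydrolyses the allylic diethyl acetal to the enal, and the liberated equatorial 8α-hydroxyl then displaces N,O-dimethylhydroxylamine from the protonated Weinreb amide (acid-catalysed lactonisation) to give the trans-fused 8,12-lactone, O9 being unable to reach C12 and O6 being blocked as the ester.

Step 13
Reactants: 19 trans-fused 8α,12-lactone with 13-NMe2
Product: 21 11(13)-methylene lactone with 10α-vinyl group, via trimethylammonium iodide 20 (not isolated)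
Conditions: MeI, MeCN, rt; then aq. NaHCO3, EtOAc, rt
Reagents that add atoms: none
Why: N-Methylation turns the amine into a leaving group and bicarbonate then effects E1cB (Hofmann-type) elimination of trimethylamine through the lactone enolate, which regenerates the C11=C13 methylene group and erases the C11 stereocenter.

Step 14
Reactants: 21 11(13)-methylene lactone with 10α-vinyl group
Product: 22 target CNP0593558.1
Conditions: VO(acac)2 (10 mol %), t-BuOOH (decane), CH2Cl2, 0 °C to rt
Reagents that add atoms: tert-butyl hydroperoxide, CC(C)(C)OO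
Why: Hydroxyl-directed epoxidation of a homoallylic alcohol: the vanadate ester of the axial 9α-OH delivers the peroxide oxygen through a chair-like six-membered array to the α face of the neighbouring equatorial vinyl group held with its CH2 terminus away from C9, which gives the (1R)-epoxide (C9–O and C1–O syn), while the electron-poor enal and methylene-lactone alkenes are inert to the electrophilic vanadium peroxide.

**Compound list**
1 | (2Z)-3-methylpent-2-en-4-yn-1-ol | C#C/C(C)=C\CO | starting material
2 | (2Z)-3-methylpent-2-en-4-ynal | C#C/C(C)=C\C=O | intermediate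
3 | ethyl 2-[(diethoxyphosphoryl)methyl]prop-2-enoate | C=C(CP(=O)(OCC)OCC)C(=O)OCC | starting material
4 | ethyl (3E,5Z)-6-methyl-2-methylideneocta-3,5-dien-7-ynoate | C=C(/C=C/C=C(/C)C#C)C(=O)OCC | intermediate
5 | (3E,5Z)-6-methyl-2-methylideneocta-3,5-dien-7-ynoic acid | C=C(/C=C/C=C(/C)C#C)C(=O)O | intermediate
6 | ethyl 2,2-diethoxyacetate | CCOC(OCC)C(=O)OCC | starting material
7 | ethynylmagnesium bromide | C#C[Mg]Br | starting material
8 | 1,1-diethoxybut-3-yn-2-one | CCOC(OCC)C(=O)C#C | intermediate
9 | (1Z)-4,4-diethoxy-3-oxobut-1-en-1-yl (3E,5Z)-6-methyl-2-methylideneocta-3,5-dien-7-ynoate | C=C(/C=C/C=C(/C)C#C)C(=O)O/C=C\C(=O)C(OCC)OCC | intermediate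
10 | cycloadduct: cyclohex-8-ene (C5–C10) cis-fused at C6/C7 to the α-methylene-γ-lactone (6β-O, 7β-C11); 5β-(2,2-diethoxyacetyl); 10β-methyl; 10α-ethynyl | C=C1C(=O)O[C@H]2[C@@H](C(=O)C(OCC)OCC)[C@](C)(C#C)C=C[C@@H]12 | intermediate
11 | 8α,9α-diol of 10 | C=C1C(=O)O[C@H]2[C@@H](C(=O)C(OCC)OCC)[C@](C)(C#C)[C@H](O)[C@H](O)[C@@H]12 | intermediate (not isolated)
12 | 8α,9α-O-isopropylidene acetal of 11 | C=C1C(=O)O[C@H]2[C@@H](C(=O)C(OCC)OCC)[C@](C)(C#C)[C@@H]3OC(C)(C)O[C@@H]3[C@@H]12 | intermediate
13 | C4-methylidene compound: as 12 with 5β-(3,3-diethoxyprop-1-en-2-yl) | C=C1C(=O)O[C@H]2[C@@H](C(=C)C(OCC)OCC)[C@](C)(C#C)[C@@H]3OC(C)(C)O[C@@H]3[C@@H]12 | intermediate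
14 | 13-(dimethylamino) adduct of 13 (C11 epimers; 10α-ethynyl) | CN(C)CC1C(=O)O[C@H]2[C@@H](C(=C)C(OCC)OCC)[C@](C)(C#C)[C@@H]3OC(C)(C)O[C@@H]3[C@@H]12 | intermediate (not isolated)
15 | 13-(dimethylamino) 6β,12-lactone with 10α-vinyl (C11 epimers) | CN(C)CC1C(=O)O[C@H]2[C@@H](C(=C)C(OCC)OCC)[C@](C)(C=C)[C@@H]3OC(C)(C)O[C@@H]3[C@@H]12 | intermediate
16 | ring-opened 6β-hydroxy N-methoxy-N-methyl amide (C12 amide; 13-NMe2; 8α,9α-acetonide; 10α-vinyl; C11 epimers) | O[C@H]1[C@@H](C(=C)C(OCC)OCC)[C@](C)(C=C)[C@@H]2OC(C)(C)O[C@@H]2[C@H]1C(CN(C)C)C(=O)N(C)OC | intermediate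
17 | (2S)-2-methylbutanoic anhydride | CC[C@H](C)C(=O)OC(=O)[C@@H](C)CC | starting material
18 | 6β-O-[(2S)-2-methylbutanoyl] ester of 16 | CC[C@H](C)C(=O)O[C@H]1[C@@H](C(=C)C(OCC)OCC)[C@](C)(C=C)[C@@H]2OC(C)(C)O[C@@H]2[C@H]1C(CN(C)C)C(=O)N(C)OC | intermediate
19 | trans-fused 8α,12-lactone; 13-NMe2 (C11 epimers); 9α-OH; 6β-(2S)-2-methylbutanoyloxy; 5β-(3-oxoprop-1-en-2-yl); 10β-methyl; 10α-vinyl | CN(C)CC1C(=O)O[C@@H]2[C@@H]1[C@@H](OC(=O)[C@@H](C)CC)[C@@H](C(=C)C=O)[C@](C)(C=C)[C@@H]2O | intermediate
20 | N-methyl ammonium iodide of 19 | C[N+](C)(C)CC1C(=O)O[C@@H]2[C@@H]1[C@@H](OC(=O)[C@@H](C)CC)[C@@H](C(=C)C=O)[C@](C)(C=C)[C@@H]2O.[I-] | intermediate (not isolated)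
21 | 1,2-deoxy precursor: 11(13)-methylene 8α,12-lactone with 10α-vinyl | C=C1C(=O)O[C@@H]2[C@@H]1[C@@H](OC(=O)[C@@H](C)CC)[C@@H](C(=C)C=O)[C@](C)(C=C)[C@@H]2O | intermediate
22 | CNP0593558.1 | C=C1C(=O)O[C@@H]2[C@@H]1[C@@H](OC(=O)[C@@H](C)CC)[C@@H](C(=C)C=O)[C@](C)([C@@H]1CO1)[C@@H]2O | target

**Step count**
Total steps: 14. Longest linear sequence: 13 (steps 1–3 and 5–14, from 1 to 22); step 4 is a one-step side branch.

**Three steps most likely to fail**

Step 6 (key cycloaddition). The diene carries an inside substituent at the terminus that becomes quaternary, the cross-conjugated triene can dimerise, and the facial control by the copper catalyst rests on a chelate model, with the face chosen by the ligand enantiomer. Fallback, setting out from 4 and 8: 8 is treated with commercial (2S)-2-methylbutanoic acid under the step-5 protocol to give (1Z)-4,4-diethoxy-3-oxobut-1-en-1-yl (2S)-2-methylbutanoate F2. F2 and ester 4 are then joined in an intermolecular Diels–Alder reaction under the step-6 copper catalyst (of whichever handedness delivers the drawn configuration) to give the cyclohexene with the ester already on O6, F3. OsO4/N-methylmorpholine N-oxide dihydroxylates C8=C9 and the 8α-hydroxyl lactonises onto the acrylate ester to give the hydroxy lactone F4. Lombardo methylenation gives the C4-methylidene acetal F5, aqueous acid gives the enal with 10α-ethynyl group F6, and Lindlar reduction brings the material back to the route at 21.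

Step 5 (Z-enol ester). The Z-isomer is the kinetic product and can drift to the E-isomer, which would give the wrong relative configuration at C5/C6. Fallback, setting out from 8: anti-hydroiodination with NaI/AcOH gives (3Z)-1,1-diethoxy-4-iodobut-3-en-2-one F1, and addition–elimination of the caesium salt of 5 (DMF, 0 °C), which keeps the alkene geometry, comes back to the route at 9.

Step 14 (C1 configuration). The chair model predicts (1R), but the rotamer with the CH2 terminus towards C9 would give the epimer. Fallback, setting out from 21: undirected epoxidation with dimethyldioxirane gives 22 together with its C1 epimer, the (1S)-epoxide F7. Hydrolytic kinetic resolution with the Co(salen)(OAc) antipode that selectively hydrolyses (S)-1,2-epoxyalkanes then turns F7 into the 1,2-diol F8, which is removed by chromatography, and the sequence comes back to the route at 22.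

**Further compounds**
F1 | step 5 | (3Z)-1,1-diethoxy-4-iodobut-3-en-2-one | CCOC(OCC)C(=O)/C=C\I
F2 | step 6 | (1Z)-4,4-diethoxy-3-oxobut-1-en-1-yl (2S)-2-methylbutanoate | CC[C@H](C)C(=O)O/C=C\C(=O)C(OCC)OCC
F3 | step 6 | intermolecular cycloadduct: ethyl 2-(cyclohex-8-en-7β-yl)acrylate with 6β-(2S)-2-methylbutanoyloxy, 5β-(2,2-diethoxyacetyl), 10β-methyl, 10α-ethynyl | C=C(C(=O)OCC)[C@@H]1C=C[C@@](C)(C#C)[C@H](C(=O)C(OCC)OCC)[C@@H]1OC(=O)[C@@H](C)CC
F4 | step 6 | 8α,12-lactone (11(13)-methylene) with 9α-OH, 6β-ester, 5β-(2,2-diethoxyacetyl), 10α-ethynyl | C=C1C(=O)O[C@@H]2[C@@H]1[C@@H](OC(=O)[C@@H](C)CC)[C@@H](C(=O)C(OCC)OCC)[C@](C)(C#C)[C@@H]2O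
F5 | step 6 | C4-methylidene acetal of F4 | C=C1C(=O)O[C@@H]2[C@@H]1[C@@H](OC(=O)[C@@H](C)CC)[C@@H](C(=C)C(OCC)OCC)[C@](C)(C#C)[C@@H]2O
F6 | step 6 | enal with 10α-ethynyl group (alkyne analogue of 21) | C=C1C(=O)O[C@@H]2[C@@H]1[C@@H](OC(=O)[C@@H](C)CC)[C@@H](C(=C)C=O)[C@](C)(C#C)[C@@H]2O
F7 | step 14 | (1S)-epoxide, C1 epimer of 22 | C=C1C(=O)O[C@@H]2[C@@H]1[C@@H](OC(=O)[C@@H](C)CC)[C@@H](C(=C)C=O)[C@](C)([C@H]1CO1)[C@@H]2O
F8 | step 14 | (1S)-1,2-diol from hydrolysis of F7 | C=C1C(=O)O[C@@H]2[C@@H]1[C@@H](OC(=O)[C@@H](C)CC)[C@@H](C(=C)C=O)[C@](C)([C@H](O)CO)[C@@H]2O
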